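**Retrosynthetic overview**

1. Target 24 comes from hydroxy aldehyde 20 by 8-O-angeloylation and Pinnick oxidation of C15; 20 already holds the full elemanolide core.
2. 20 comes in one pot from acyclic furan 14: furan → (Z)-ene-dial, C6–C7 macrocyclising allylboration (the bond nature makes from farnesyl C1/C10), 6,12-lactonisation, then Cope rearrangement of the 15-oxogermacranolide.
3. 14 comes from ynoate 12 (syn-hydroalumination/borylmethylation fixes the allylboronate geometry), 12 from aldehyde 10, 10 from furan 8.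
4. 8 comes from diene 5 and 3-bromofuran (hydroboration/Suzuki); 5 from alkyne 3 (Zr-catalysed carboalumination/vinylation sets the 1(10)E alkene).
5. 3 comes from (R)-glycidol and acetylide: C8 is the only stereocentre brought in and controls C6/C7 (macrocyclisation) and then C5/C10 (Cope). Ring order: ten-membered carbocycle → γ-lactone → six-membered ring.

Assumption: germacrane/elemane numbering (C1–C15) is used for every intermediate; the target is 8α-angeloyloxyelema-1,3,11(13)-trien-15-oic acid 12,6α-olide, (5R,6R,7R,8S,10S).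

**Route**

Step 1
Reactants: 1 (R)-glycidol
Product: 2 (S)-pent-4-yne-1,2-diol
Conditions: LiC≡CH·H2NCH2CH2NH2 (2.5 equiv), DMSO, 0 °C → rt; H2O
Reagents that add atoms: lithium acetylide ethylenediamine complex, [Li+].[C-]#C.NCCN
Why: Acetylide SN2 opening of the epoxide at its unsubstituted carbon (the Payne shift of the glycidol alkoxide is degenerate), so the carbinol centre is carried over unchanged and becomes C8 (S) of the target.

Step 2
Reactants: 2 (S)-pent-4-yne-1,2-diol
Product: 3 (S)-4,5-bis(triethylsilyloxy)pent-1-yne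
Conditions: Et3SiCl (2.3 equiv), imidazole, CH2Cl2, 0 °C → rt
Reagents that add atoms: chlorotriethylsilane, CC[Si](Cl)(CC)CC
Why: Standard silylation of both hydroxyls; the primary TES ether is the later aldehyde precursor and the secondary one masks O-8 through the ring-forming cascade.

Step 3
Reactants: 3 (S)-4,5-bis(triethylsilyloxy)pent-1-yne
Product: 5 (2S,4E)-4-methyl-1,2-bis(triethylsilyloxy)hepta-4,6-diene, via alkenylalane 4 (not isolated)
Conditions: Me3Al (2.5 equiv), Cp2ZrCl2 (20 mol %), CH2Cl2, 0 °C → rt; then CH2=CHBr, Pd(PPh3)4 (5 mol %), ZnCl2 (20 mol %), THF, rt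
Reagents that add atoms: trimethylaluminium, C[Al](C)C; vinyl bromide, C=CBr
Why: Negishi zirconium-catalysed syn-methylalumination puts CH3 on the internal and aluminium on the terminal alkyne carbon, and the alkenylalane is cross-coupled in the same pot with vinyl bromide under zerovalent palladium catalysis (Negishi coupling) with retention, fixing the 1(10)E trisubstituted alkene.

Step 4
Reactants: 5 (2S,4E)-4-methyl-1,2-bis(triethylsilyloxy)hepta-4,6-diene; 6 3-bromofuran
Product: 8 3-[(3E,6S)-4-methyl-6,7-bis(triethylsilyloxy)hept-3-en-1-yl]furan, via alkyl-9-BBN 7 (not isolated)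
Conditions: 9-BBN, THF, 0 °C → rt; then 6, Pd(dppf)Cl2 (5 mol %), K3PO4, DMF/H2O, 50 °C
Reagents that add atoms: none
Why: 9-BBN hydroborates only the terminal carbon of the diene (the trisubstituted alkene is inert) and the B-alkyl-9-BBN undergoes B-alkyl Suzuki–Miyaura coupling with the heteroaryl bromide; the 3-substituted furan is a masked (Z)-ene-dial that encodes the 4,5-geometry.

Step 5
Reactants: 8 3-[(3E,6S)-4-methyl-6,7-bis(triethylsilyloxy)hept-3-en-1-yl]furan
Product: 10 (2S,4E)-7-(furan-3-yl)-4-methyl-2-(triethylsilyloxy)hept-4-enal, via alkoxysulfonium chloride 9 (not isolated)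
Conditions: (COCl)2, DMSO, CH2Cl2, −78 → −30 °C; Et3N, −78 °C → rt
Reagents that add atoms: none
Why: Under Swern conditions the chlorosulfonium reagent desilylates and oxidises the primary TES ether while the hindered secondary TES ether survives (Swern oxidation of a primary silyl ether), giving the α-silyloxy aldehyde without touching C8.

Step 6
Reactants: 10 (2S,4E)-7-(furan-3-yl)-4-methyl-2-(triethylsilyloxy)hept-4-enal
Product: 12 methyl (4S,6E)-9-(furan-3-yl)-6-methyl-4-(triethylsilyloxy)non-6-en-2-ynoate, via terminal alkyne 11 (not isolated)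
Conditions: Me3SiCHN2, LiN(iPr)2, THF, −78 → 0 °C; then LiN(iPr)2, −78 °C; ClCO2Me
Reagents that add atoms: trimethylsilyldiazomethane, C[Si](C)(C)C=[N+]=[N-]; methyl chloroformate, COC(=O)Cl
Why: Colvin homologation (Peterson-type elimination, then 1,2-H shift of the alkylidene carbene) turns the aldehyde into the terminal alkyne at low temperature without epimerising the α-silyloxy centre, and the acetylide made in the same pot is acylated by methyl chloroformate.

Step 7
Reactants: 12 methyl (4S,6E)-9-(furan-3-yl)-6-methyl-4-(triethylsilyloxy)non-6-en-2-ynoate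
Product: 14 methyl (2Z,4S,6E)-9-(furan-3-yl)-6-methyl-2-[(4,4,5,5-tetramethyl-1,3,2-dioxaborolan-2-yl)methyl]-4-(triethylsilyloxy)nona-2,6-dienoate, via vinylalane 13 (not isolated)
Conditions: iBu2AlH, HMPA, THF, 0 °C; then ICH2Bpin, CuI (10 mol %), 0 °C → rt
Reagents that add atoms: 2-(iodomethyl)-4,4,5,5-tetramethyl-1,3,2-dioxaborolane, ICB1OC(C)(C)C(C)(C)O1
Why: Proposed new method: the iBu2AlH–HMPA complex adds hydride conjugately and syn across the ynoate to give the α-alumino enoate, and its copper-catalysed alkylation by ICH2Bpin (boron ate complex, then 1,2-shift with loss of iodide) goes with retention, so C8 ends cis to the ester and trans to CH2B; the closest known reactions are the hydroalumination of ynoates followed by copper-catalysed allylation, and the trapping of α-cuprio enoates from ynoate carbocupration with ICH2Bpin to make 2-alkoxycarbonylallylboronates.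

Step 8
Reactants: 14 methyl (2Z,4S,6E)-9-(furan-3-yl)-6-methyl-2-[(4,4,5,5-tetramethyl-1,3,2-dioxaborolan-2-yl)methyl]-4-(triethylsilyloxy)nona-2,6-dienoate
Product: 20 8α-hydroxy-15-oxoelema-1,3,11(13)-trien-12,6α-olide, via furan endoperoxide 15 (not isolated), via ene-dial boronate 16 (not isolated), via macrocyclic borate 17 (not isolated), via germacranolide aldehyde 18 (not isolated), via silyl elemanolide aldehyde 19 (not isolated)
Conditions: O2, hν, tetraphenylporphyrin (1 mol %), CH2Cl2, −78 °C; Me2S, −78 → 0 °C; evaporate from toluene; syringe-pump addition (20 h) to Sc(OTf)3 (20 mol %), toluene, 40 °C (final 0.005 M); 70 °C, 3 h; then 1 M HCl, THF, rt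
Reagents that add atoms: dioxygen, O=O
Why: Proposed new method: singlet-oxygen [4+2] cycloaddition to the furan and sulfide reduction unveil the (Z)-ene-dial; the allylboronate then adds through its γ-carbon C7 to the C6 aldehyde (attack at C15 would need a nine-membered ring holding an E-alkene) in a closed Zimmerman–Traxler chair with C5 and C8 both equatorial (6,7-trans) and the C8 silyloxy group anti to the forming bond, H-8 being turned toward the ester by allylic strain (7,8-trans); the borate lactonises onto the methyl ester, the 15-oxogermacra-1(10),4-diene undergoes Cope rearrangement through the chair of the crossed E,E-diene to set 5α-H and 10β-CH3, and acid removes the TES group; the closest known reactions are the stereospecific Lewis-acid-catalysed additions of 2-alkoxycarbonylallylboronates to aldehydes giving α-methylene-γ-lactones, chromium-mediated C6–C7 closures of the costunolide ring, and the facile Cope rearrangement of 15-oxogermacranolides to elemanolides.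

Step 9
Reactants: 20 8α-hydroxy-15-oxoelema-1,3,11(13)-trien-12,6α-olide; 21 angelic acid
Product: 23 8α-angeloyloxy-15-oxoelema-1,3,11(13)-trien-12,6α-olide, via mixed anhydride 22 (not isolated)
Conditions: 21, 2,4,6-Cl3C6H2COCl, Et3N, toluene, rt; then 20, toluene, 75 °C
Reagents that add atoms: none
Why: Yamaguchi esterification through the mixed anhydride acylates the equatorial 8α-hydroxyl with retention and is the standard way to make angelates with little Z→E isomerisation to the tiglate.

Step 10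
Reactants: 23 8α-angeloyloxy-15-oxoelema-1,3,11(13)-trien-12,6α-olide
Product: 24 8α-angeloyloxyelema-1,3,11(13)-trien-15-oic acid 12,6α-olide (target)
Conditions: NaClO2, NaH2PO4, 2-methyl-2-butene, tBuOH/H2O, 0 °C → rt
Reagents that add atoms: sodium chlorite, [Na+].[O-]Cl=O
Why: Pinnick oxidation converts the 2-substituted acrolein into the acrylic acid chemoselectively, the alkene scavenger keeping HOCl away from the vinyl, exo-methylene and angelate groups; no stereocentre is touched.

**Compound list**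

1 | (R)-glycidol | OC[C@@H]1CO1 | starting material
2 | (S)-pent-4-yne-1,2-diol | C#CC[C@H](O)CO | intermediate
3 | (S)-4,5-bis(triethylsilyloxy)pent-1-yne | C#CC[C@H](O[Si](CC)(CC)CC)CO[Si](CC)(CC)CC | intermediate
4 | dimethyl[(1E,4S)-2-methyl-4,5-bis(triethylsilyloxy)pent-1-en-1-yl]alane | C[Al](C)/C=C(\C)C[C@H](O[Si](CC)(CC)CC)CO[Si](CC)(CC)CC | intermediate
5 | (2S,4E)-4-methyl-1,2-bis(triethylsilyloxy)hepta-4,6-diene | C=C/C=C(\C)C[C@H](O[Si](CC)(CC)CC)CO[Si](CC)(CC)CC | intermediate
6 | 3-bromofuran | Brc1ccoc1 | starting material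
7 | 9-[(3E,6S)-4-methyl-6,7-bis(triethylsilyloxy)hept-3-en-1-yl]-9-borabicyclo[3.3.1]nonane | C(C/C=C(\C)C[C@H](O[Si](CC)(CC)CC)CO[Si](CC)(CC)CC)B1C2CCCC1CCC2 | intermediate
8 | 3-[(3E,6S)-4-methyl-6,7-bis(triethylsilyloxy)hept-3-en-1-yl]furan | o1ccc(CC/C=C(\C)C[C@H](O[Si](CC)(CC)CC)CO[Si](CC)(CC)CC)c1 | intermediate
9 | {[(2S,4E)-7-(furan-3-yl)-4-methyl-2-(triethylsilyloxy)hept-4-en-1-yl]oxy}dimethylsulfonium chloride | o1ccc(CC/C=C(\C)C[C@H](O[Si](CC)(CC)CC)CO[S+](C)C)c1.[Cl-] | intermediate
10 | (2S,4E)-7-(furan-3-yl)-4-methyl-2-(triethylsilyloxy)hept-4-enal | o1ccc(CC/C=C(\C)C[C@H](O[Si](CC)(CC)CC)C=O)c1 | intermediate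
11 | 3-[(3E,6S)-4-methyl-6-(triethylsilyloxy)oct-3-en-7-yn-1-yl]furan | o1ccc(CC/C=C(\C)C[C@H](O[Si](CC)(CC)CC)C#C)c1 | intermediate
12 | methyl (4S,6E)-9-(furan-3-yl)-6-methyl-4-(triethylsilyloxy)non-6-en-2-ynoate | o1ccc(CC/C=C(\C)C[C@H](O[Si](CC)(CC)CC)C#CC(=O)OC)c1 | intermediate
13 | methyl (2E,4S,6E)-2-(diisobutylalumanyl)-9-(furan-3-yl)-6-methyl-4-(triethylsilyloxy)nona-2,6-dienoate (Al cis to H-7) | o1ccc(CC/C=C(\C)C[C@H](O[Si](CC)(CC)CC)/C=C(/[Al](CC(C)C)CC(C)C)C(=O)OC)c1 | intermediate
14 | methyl (2Z,4S,6E)-9-(furan-3-yl)-6-methyl-2-[(4,4,5,5-tetramethyl-1,3,2-dioxaborolan-2-yl)methyl]-4-(triethylsilyloxy)nona-2,6-dienoate | o1ccc(CC/C=C(\C)C[C@H](O[Si](CC)(CC)CC)/C=C(/CB2OC(C)(C)C(C)(C)O2)C(=O)OC)c1 | intermediate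
15 | 2,3,7-trioxabicyclo[2.2.1]hept-5-ene endoperoxide of 14, side chain on C5 (both bridgehead configurations) | C1(CC/C=C(\C)C[C@H](O[Si](CC)(CC)CC)/C=C(/CB3OC(C)(C)C(C)(C)O3)C(=O)OC)=CC2OOC1O2 | intermediate
16 | methyl (2Z,4S,6E,10Z)-10-formyl-6-methyl-12-oxo-2-[(4,4,5,5-tetramethyl-1,3,2-dioxaborolan-2-yl)methyl]-4-(triethylsilyloxy)dodeca-2,6,10-trienoate | O=C/C(=C\C=O)CC/C=C(\C)C[C@H](O[Si](CC)(CC)CC)/C=C(/CB1OC(C)(C)C(C)(C)O1)C(=O)OC | intermediate
17 | methyl 15-oxo-6α-[(pinacolboryl)oxy]-8α-(triethylsilyloxy)germacra-1(10)E,4Z,11(13)-trien-12-oate (7α-H) | C/C1=C\CC/C(C=O)=C/[C@@H](OB2OC(C)(C)C(C)(C)O2)[C@H](C(=C)C(=O)OC)[C@@H](O[Si](CC)(CC)CC)C1 | intermediate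
18 | 15-oxo-8α-(triethylsilyloxy)germacra-1(10)E,4Z,11(13)-trien-12,6α-olide (6β-H, 7α-H) | C/C1=C\CC/C(C=O)=C/[C@H]2OC(=O)C(=C)[C@@H]2[C@@H](O[Si](CC)(CC)CC)C1 | intermediate
19 | 15-oxo-8α-(triethylsilyloxy)elema-1,3,11(13)-trien-12,6α-olide (5α-H, 10β-CH3) | C=C[C@]1(C)C[C@H](O[Si](CC)(CC)CC)[C@H]2C(=C)C(=O)O[C@@H]2[C@H]1C(=C)C=O | intermediate
20 | 8α-hydroxy-15-oxoelema-1,3,11(13)-trien-12,6α-olide | C=C[C@]1(C)C[C@H](O)[C@H]2C(=C)C(=O)O[C@@H]2[C@H]1C(=C)C=O | intermediate
21 | angelic acid, (Z)-2-methylbut-2-enoic acid | C/C=C(/C)C(=O)O | starting material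
22 | angelic 2,4,6-trichlorobenzoic anhydride | C/C=C(/C)C(=O)OC(=O)c1c(Cl)cc(Cl)cc1Cl | intermediate
23 | 8α-angeloyloxy-15-oxoelema-1,3,11(13)-trien-12,6α-olide | C=C[C@]1(C)C[C@H](OC(=O)/C(C)=C\C)[C@H]2C(=C)C(=O)O[C@@H]2[C@H]1C(=C)C=O | intermediate
24 | 8α-angeloyloxyelema-1,3,11(13)-trien-15-oic acid 12,6α-olide, (5R,6R,7R,8S,10S) | C=C[C@]1(C)C[C@H](OC(=O)/C(C)=C\C)[C@H]2C(=C)C(=O)O[C@@H]2[C@H]1C(=C)C(=O)O | target

**Step count and risks**

Total step count: 10. Longest linear sequence: 10 (fully linear from (R)-glycidol).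

The three steps most likely to fail:

Step 8 is the largest risk. The macrocyclising allylboration has no direct precedent for a ten-membered ring and may be slow. Sc(OTf)3 could instead drive a Prins-type closure of the C15 aldehyde onto the 1(10)-alkene. The 6,7-trans/7,8-trans outcome rests on the chair model. The fallback sets out from 12. Hydroalumination as in step 7, but with paraformaldehyde as the electrophile, gives methyl (2Z,4S,6E)-9-(furan-3-yl)-2-(hydroxymethyl)-6-methyl-4-(triethylsilyloxy)nona-2,6-dienoate F1. CBr4/PPh3 converts it into the allylic bromide methyl (2E,4S,6E)-2-(bromomethyl)-9-(furan-3-yl)-6-methyl-4-(triethylsilyloxy)nona-2,6-dienoate F2. Photooxygenation and Me2S reduction as in step 8 give the bromo ene-dial methyl (2E,4S,6E,10Z)-2-(bromomethyl)-10-formyl-6-methyl-12-oxo-4-(triethylsilyloxy)dodeca-2,6,10-trienoate F3. Slow addition of F3 to CrCl2 in THF (divalent chromium, Nozaki–Hiyama–Kishi-type allylation; fast, but the allylchromium can lose its geometry before ring closure) closes the C6–C7 bond and the chromium alkoxide lactonises. This comes back to the route at 18, which is heated and treated with acid as in step 8.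

Step 7 is the second risk. The vinylalane may alkylate poorly with ICH2Bpin, or lose the γ-silyloxy group to give an allene. The fallback sets out from 12. Pd(PPh3)4-catalysed syn-hydrostannation with Bu3SnH puts tin α to the ester and gives methyl (2E,4S,6E)-9-(furan-3-yl)-6-methyl-2-(tributylstannyl)-4-(triethylsilyloxy)nona-2,6-dienoate F4. I2 gives, with retention, methyl (2E,4S,6E)-9-(furan-3-yl)-2-iodo-6-methyl-4-(triethylsilyloxy)nona-2,6-dienoate F5. Negishi coupling of F5 with IZnCH2Bpin under Pd(PPh3)4 comes back to the route at 14 with the same alkene geometry.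

Step 9 is the third risk. The angelate can isomerise to the tiglate, and the 2-substituted acrolein is sensitive to amine bases (double-bond migration toward C5). The fallback sets out from 20 and reverses the order. Pinnick oxidation first gives 8α-hydroxyelema-1,3,11(13)-trien-15-oic acid 12,6α-olide F6. Acylation of F6 with an excess of mixed anhydride 22, followed by aqueous NaHCO3 hydrolysis of the carboxylic mixed anhydride formed at C15, comes back to the route at 24.

**Further compounds**

F1 | step 8 | methyl (2Z,4S,6E)-9-(furan-3-yl)-2-(hydroxymethyl)-6-methyl-4-(triethylsilyloxy)nona-2,6-dienoate | o1ccc(CC/C=C(\C)C[C@H](O[Si](CC)(CC)CC)/C=C(/CO)C(=O)OC)c1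
F2 | step 8 | methyl (2E,4S,6E)-2-(bromomethyl)-9-(furan-3-yl)-6-methyl-4-(triethylsilyloxy)nona-2,6-dienoate | o1ccc(CC/C=C(\C)C[C@H](O[Si](CC)(CC)CC)/C=C(/CBr)C(=O)OC)c1
F3 | step 8 | methyl (2E,4S,6E,10Z)-2-(bromomethyl)-10-formyl-6-methyl-12-oxo-4-(triethylsilyloxy)dodeca-2,6,10-trienoate | O=C/C(=C\C=O)CC/C=C(\C)C[C@H](O[Si](CC)(CC)CC)/C=C(/CBr)C(=O)OC
F4 | step 7 | methyl (2E,4S,6E)-9-(furan-3-yl)-6-methyl-2-(tributylstannyl)-4-(triethylsilyloxy)nona-2,6-dienoate | o1ccc(CC/C=C(\C)C[C@H](O[Si](CC)(CC)CC)/C=C(/[Sn](CCCC)(CCCC)CCCC)C(=O)OC)c1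
F5 | step 7 | methyl (2E,4S,6E)-9-(furan-3-yl)-2-iodo-6-methyl-4-(triethylsilyloxy)nona-2,6-dienoate | o1ccc(CC/C=C(\C)C[C@H](O[Si](CC)(CC)CC)/C=C(/I)C(=O)OC)c1
F6 | step 9 | 8α-hydroxyelema-1,3,11(13)-trien-15-oic acid 12,6α-olide | C=C[C@]1(C)C[C@H](O)[C@H]2C(=C)C(=O)O[C@@H]2[C@H]1C(=C)C(=O)O
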